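**Retrosynthetic overview**
1. The furanone ring (O–C3=C2–C1(=O)–C10) is opened to the γ-hydroxy ynone HO–C10(CH3)–C1≡C2–C3(=O); the oxa-bridge C10–O–C3 is closed last, transannularly, by gold-catalysed cycloisomerization.
2. Key disconnection C1–C10: the ten-membered carbocycle is closed by addition of a C1 alkynylchromium terminus to the C10 methyl ketone. The enabling feature is that C10, the quaternary oxygen-bearing carbon shared by the furanone and the ten-membered ring, is bonded directly to the carbonyl carbon C1, so at the alkyne oxidation level C1 is an acetylide and C10 a methyl ketone that already carries the C14 methyl.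
3. C4–C5: Nozaki–Hiyama–Kishi union of a C1–C4 iodoallyl alkyne fragment with a C5–C14 lactone aldehyde (Felkin control at C5).
4. Lactone aldehyde: C7–C8 by allylboration of a C8–C10 ketal aldehyde with a chiral 2-(methoxycarbonyl)allylboronate made from crotonaldehyde and methyl propiolate; this builds the trans α-methylene-γ-butyrolactone, and C6 is then inverted by Mitsunobu esterification with methacrylic acid.
5. Ring order: γ-lactone (step 5), ten-membered carbocycle (step 16), furanone bridge (step 19).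

Key step: step 16

Remark: carbon numbers C1–C15 are those of the germacrane skeleton of the target (C1 ketone, C2=C3, C4=C15H2, C5–OH, C6–O-methacrylate, C7–C11(=C13H2)–C12 lactone carbonyl, C8 lactone oxygen, C10–C14H3); the C3 configuration of the western fragment is arbitrary (3R chosen) because C3 is oxidized in step 18.

**Step 1**
Reactants: 1 ethyl 2-(2-methyl-1,3-dioxolan-2-yl)acetate
Product: 2 2-(2-methyl-1,3-dioxolan-2-yl)acetaldehyde
Conditions: i-Bu2AlH (1.05 equiv), CH2Cl2, −78 °C
Reagents that add atoms: none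
Why: Partial ester reduction with i-Bu2AlH at −78 °C stops at the aluminium hemiacetal, which collapses to the aldehyde on work-up while the dioxolane keeps the future C10 ketone masked; no stereocentre is formed.

**Step 2**
Reactants: 3 (E)-but-2-enal; 4 methyl prop-2-ynoate
Product: 5 methyl (4R,5E)-4-hydroxyhept-5-en-2-ynoate
Conditions: Me2Zn (3 equiv), ProPhenol ligand (10 mol %, antipode giving 4R), toluene, 0 °C
Reagents that add atoms: none
Why: Zinc-ProPhenol-catalysed enantioselective alkynylation of an enal delivers the zinc acetylide to one aldehyde face and sets the carbinol that becomes C6, deliberately in the configuration opposite to the target because it is inverted in step 7.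

**Step 3**
Reactants: 5 methyl (4R,5E)-4-hydroxyhept-5-en-2-ynoate
Product: 6 methyl (4R,5E)-4-(triethylsilyloxy)hept-5-en-2-ynoate
Conditions: TESCl, imidazole, CH2Cl2, 0 °C
Reagents that add atoms: chlorotriethylsilane, CC[Si](Cl)(CC)CC
Why: Imidazole-promoted silylation of a secondary alcohol blocks the carbinol for the hydroalumination and allylboration; the stereocentre is untouched.

**Step 4**
Reactants: 6 methyl (4R,5E)-4-(triethylsilyloxy)hept-5-en-2-ynoate
Product: 8 methyl (2Z,4R,5E)-2-[(4,4,5,5-tetramethyl-1,3,2-dioxaborolan-2-yl)methyl]-4-(triethylsilyloxy)hepta-2,5-dienoate, via alkenylalane 7 (not isolated)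
Conditions: i-Bu2AlH, HMPA, THF, 0 °C; then ICH2Bpin, 0 °C to rt
Reagents that add atoms: 2-(iodomethyl)-4,4,5,5-tetramethyl-1,3,2-dioxaborolane, ICB1OC(C)(C)C(C)(C)O1
Why: Syn hydroalumination of the ynoate by the i-Bu2AlH–HMPA complex puts aluminium on C11 and hydrogen on C7, and Matteson-type homologation with the iodomethylboronate (boron ate complex, then 1,2-shift with loss of iodide) transfers the alkenyl group with retention of geometry, so C6 ends trans to the CH2B group; no stereocentre is formed.

**Step 5**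
Reactants: 8 the allylboronate from step 4; 2 2-(2-methyl-1,3-dioxolan-2-yl)acetaldehyde
Product: 10 (4R,5S)-5-[(2-methyl-1,3-dioxolan-2-yl)methyl]-3-methylidene-4-[(1R,2E)-1-(triethylsilyloxy)but-2-en-1-yl]oxolan-2-one, via borate adduct 9 (not isolated)
Conditions: toluene, 80 °C, 48 h; then PPTS (10 mol %), rt
Reagents that add atoms: none
Why: 2-(Alkoxycarbonyl)allylboration through a chair Zimmerman–Traxler transition state places the C6 substituent (trans to CH2B) equatorial, giving the anti adduct and hence the trans β,γ-disubstituted α-methylene-γ-butyrolactone, while A1,3 strain with the cis ester holds C6–H in the alkene plane so the aldehyde adds to C7 anti to the C6 silyloxy group, which sets C7 and C8 as in the target with C6 still of the opposite configuration.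

**Step 6**
Reactants: 10 the silyloxy ketal lactone from step 5
Product: 11 (4S,5S)-4-[(1R,2E)-1-hydroxybut-2-en-1-yl]-3-methylidene-5-(2-oxopropyl)oxolan-2-one
Conditions: TsOH·H2O (10 mol %), acetone/H2O (10:1), rt
Reagents that add atoms: water, O
Why: Acid-catalysed transketalization to acetone and hydrolysis of the triethylsilyl ether proceed under conditions that leave the α-methylene lactone and the allylic carbinol intact; no stereocentre changes (the C7 descriptor changes only through substituent priorities).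

**Step 7**
Reactants: 11 the hydroxy keto lactone from step 6
Product: 12 (1S,2E)-1-[(2S,3R)-4-methylidene-5-oxo-2-(2-oxopropyl)oxolan-3-yl]but-2-en-1-yl 2-methylprop-2-enoate
Conditions: PPh3, DIAD, methacrylic acid, toluene, 0 °C to rt (betaine preformed)
Reagents that add atoms: methacrylic acid, C=C(C)C(=O)O
Why: Mitsunobu esterification displaces the alkoxyphosphonium ion of the allylic C6 alcohol by methacrylate in an SN2 reaction with inversion, which installs the C6 ester and corrects C6 to the configuration of the target in one operation.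

**Step 8**
Reactants: 12 the methacrylate from step 7
Product: 14 (1R)-1-[(2S,3R)-4-methylidene-5-oxo-2-(2-oxopropyl)oxolan-3-yl]-2-oxoethyl 2-methylprop-2-enoate, via ozonide 13 (not isolated)
Conditions: O3, CH2Cl2, −78 °C (Sudan Red 7B end point); then Me2S, −78 °C to rt
Reagents that add atoms: ozone, [O-][O+]=O
Why: Ozonolysis attacks the electron-rich 1,2-disubstituted propenyl double bond much faster than the two conjugated 1,1-disubstituted alkenes, and reductive work-up of the ozonide gives the α-acyloxy aldehyde (C5) without touching C6.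

**Step 9**
Reactants: 15 prop-2-yn-1-ol
Product: 16 2-iodoprop-2-en-1-ol
Conditions: NaI, TMSCl, H2O, MeCN, rt
Reagents that add atoms: sodium iodide, [Na+].[I-]
Why: Markovnikov hydroiodination of the terminal alkyne by HI generated in the flask from TMSCl, NaI and water gives the 2-iodoalkene regioselectively; no stereocentre is formed.

**Step 10**
Reactants: 16 2-iodoprop-2-en-1-ol
Product: 17 2-iodoprop-2-enal
Conditions: activated MnO2 (10 equiv), CH2Cl2, rt; filtered solution used directly
Reagents that add atoms: none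
Why: Allylic oxidation with MnO2 is selective for the allylic alcohol and stops at the enal, which is used in solution because it is volatile and labile.

**Step 11**
Reactants: 17 2-iodoprop-2-enal; 18 ethynyl(trimethyl)silane
Product: 19 (3R)-2-iodo-5-(trimethylsilyl)pent-1-en-4-yn-3-ol
Conditions: Me2Zn (3 equiv), ProPhenol ligand (10 mol %, antipode giving 3R), toluene, 0 °C
Reagents that add atoms: none
Why: Zinc-ProPhenol-catalysed enantioselective alkynylation of the enal sets the C3 carbinol, which serves only as a defined placeholder until it is oxidized in step 18.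

**Step 12**
Reactants: 19 (3R)-2-iodo-5-(trimethylsilyl)pent-1-en-4-yn-3-ol
Product: 20 triethyl{[(3R)-2-iodo-5-(trimethylsilyl)pent-1-en-4-yn-3-yl]oxy}silane
Conditions: TESCl, imidazole, CH2Cl2, 0 °C
Reagents that add atoms: chlorotriethylsilane, CC[Si](Cl)(CC)CC
Why: Standard silylation gives a C3 ether that can later be cleaved selectively in the presence of a tert-butyldimethylsilyl ether; the stereocentre is untouched.

**Step 13**
Reactants: 14 the lactone aldehyde from step 8; 20 the vinyl iodide from step 12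
Product: 21 (1R,2S,4S)-2-hydroxy-3-methylidene-1-[(2S,3R)-4-methylidene-5-oxo-2-(2-oxopropyl)oxolan-3-yl]-4-(triethylsilyloxy)-6-(trimethylsilyl)hex-5-yn-1-yl 2-methylprop-2-enoate
Conditions: CrCl2 (5 equiv), NiCl2 (2 mol %), DMSO/THF, rt
Reagents that add atoms: none
Why: Nozaki–Hiyama–Kishi coupling adds the alkenylchromium species formed from the vinyl iodide under nickel catalysis to the aldehyde only (methyl ketone, esters and silylalkyne are inert), and Felkin–Anh addition anti to the α-acyloxy group sets the C5 carbinol (5S), the 5,6-anti arrangement of the target.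

**Step 14**
Reactants: 21 the allylic alcohol from step 13
Product: 22 (1R,2S,4S)-2-(tert-butyldimethylsilyloxy)-3-methylidene-1-[(2S,3R)-4-methylidene-5-oxo-2-(2-oxopropyl)oxolan-3-yl]-4-(triethylsilyloxy)-6-(trimethylsilyl)hex-5-yn-1-yl 2-methylprop-2-enoate
Conditions: TBSOTf, 2,6-lutidine, CH2Cl2, −78 °C
Reagents that add atoms: tert-butyldimethylsilyl triflate, CC(C)(C)[Si](C)(C)OS(=O)(=O)C(F)(F)F
Why: Silylation of the C5 alcohol with the silyl triflate at −78 °C is faster than enol silylation of the methyl ketone and blocks acyl migration from C6; no stereocentre changes.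

**Step 15**
Reactants: 22 the silylalkyne from step 14
Product: 23 (1R,2S,4S)-2-(tert-butyldimethylsilyloxy)-6-iodo-3-methylidene-1-[(2S,3R)-4-methylidene-5-oxo-2-(2-oxopropyl)oxolan-3-yl]-4-(triethylsilyloxy)hex-5-yn-1-yl 2-methylprop-2-enoate
Conditions: NIS (1.2 equiv), AgNO3 (10 mol %), DMF, rt, dark
Reagents that add atoms: N-iodosuccinimide, O=C1CCC(=O)N1I
Why: Silver-catalysed iododesilylation converts the alkynyl C–Si bond through a silver acetylide into the C–I bond needed for chromium insertion, without touching the alkenes, the ketone or the silyl ethers.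

**Step 16**
Reactants: 23 the iodoalkyne methyl ketone from step 15
Product: 25 (3R,5S,6R,7R,8S,10S)-5-(tert-butyldimethylsilyloxy)-10-hydroxy-6-(methacryloyloxy)-3-(triethylsilyloxy)germacra-4(15),11(13)-dien-1-yn-12,8-olide, via alkynylchromium dichloride 24 (not isolated)
Conditions: CrCl2 (10 equiv), dry DMF, 25 °C, slow addition of 23 to a final 2 mM
Reagents that add atoms: none
Why: Two equivalents of CrCl2 (divalent chromium) reduce the C(sp)–I bond to the alkynylchromium dichloride 24 (trivalent chromium), which adds to the C10 methyl ketone in a Nozaki–Hiyama–Kishi, Barbier-type 1,2-addition. The closest precedents are CrCl2-mediated iodoalkyne–aldehyde closures of ten-membered cycloalkynols and the intermolecular addition of alkynylchromium reagents to ketones. The ten-membered carbocycle closes by 10-exo-trig attack of C1 on the carbonyl carbon C10, helped by the trans-fused lactone across C7–C8 and the sp2 centre C4, which restrict the seco chain, and by the linear C10–C1≡C2–C3 unit, which relieves transannular strain. The new quaternary centre C10 (10S) is controlled by C8: ring closure requires C7 and C1 to lie gauche about C8–C9 and C9–C10 with the same helical sense, and when the oxophilic trivalent chromium bridges the ketone oxygen and the C8 ring oxygen the tethered alkyne reaches only the ketone face that gives the 8,10-anti carbinol. The step needs chemoselectivity for the ketone over lactone, methacrylate and conjugated alkenes, which the low basicity and nucleophilicity of alkynylchromium species secure, and it needs ring closure to outrun protonation, which slow addition to excess CrCl2 in dry DMF secures.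

**Step 17**
Reactants: 25 the macrocyclic tertiary alcohol from step 16
Product: 26 (3R,5S,6R,7R,8S,10S)-5-(tert-butyldimethylsilyloxy)-3,10-dihydroxy-6-(methacryloyloxy)germacra-4(15),11(13)-dien-1-yn-12,8-olide
Conditions: PPTS (0.2 equiv), MeOH/CH2Cl2 (1:1), 0 °C
Reagents that add atoms: none
Why: Mild acid-catalysed methanolysis cleaves the more labile triethylsilyl ether at C3 while the tert-butyldimethylsilyl ether at C5 and the tertiary C10 alcohol are retained.

**Step 18**
Reactants: 26 the diol from step 17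
Product: 27 (5S,6R,7R,8S,10S)-5-(tert-butyldimethylsilyloxy)-10-hydroxy-6-(methacryloyloxy)-3-oxogermacra-4(15),11(13)-dien-1-yn-12,8-olide
Conditions: activated MnO2 (20 equiv), CH2Cl2, rt
Reagents that add atoms: none
Why: MnO2 oxidizes only the propargylic and allylic C3 alcohol (the tertiary C10 alcohol cannot be oxidized and C5 is silylated), giving the γ-hydroxy ynone and erasing the C3 stereocentre.

**Step 19**
Reactants: 27 the γ-hydroxy ynone from step 18
Product: 28 (5S,6R,7R,8S,10S)-5-(tert-butyldimethylsilyloxy)-3,10-epoxy-6-(methacryloyloxy)-1-oxogermacra-2,4(15),11(13)-trien-12,8-olide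
Conditions: (p-CF3C6H4)3PAuCl (5 mol %), AgOTf (5 mol %), toluene (not dried), rt
Reagents that add atoms: none
Why: Monovalent gold activates the ynone for conjugate hydration at C1 by adventitious water, and the resulting 1,3-diketone is trapped transannularly by the C10 hydroxyl at C3 (5-exo-trig) with loss of water, the known cycloisomerization of γ-hydroxy ynones to 3(2H)-furanones; C10 is untouched.

**Step 20**
Reactants: 28 the silylated furanone from step 19
Product: 29 (5S,6R,7R,8S,10S)-3,10-epoxy-5-hydroxy-6-(methacryloyloxy)-1-oxogermacra-2,4(15),11(13)-trien-12,8-olide (CNP0142847.1)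
Conditions: HF·pyridine, pyridine, THF, 0 °C to rt
Reagents that add atoms: none
Why: Buffered fluoride desilylation removes the last silyl ether under conditions that should not promote acyl migration from C6 to C5 or conjugate addition to the α-methylene lactone.

**Compound list**
1 | ethyl 2-(2-methyl-1,3-dioxolan-2-yl)acetate | CCOC(=O)CC1(C)OCCO1 | starting material
2 | 2-(2-methyl-1,3-dioxolan-2-yl)acetaldehyde | O=CCC1(C)OCCO1 | intermediate
3 | (E)-but-2-enal | C/C=C/C=O | starting material
4 | methyl prop-2-ynoate | C#CC(=O)OC | starting material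
5 | methyl (4R,5E)-4-hydroxyhept-5-en-2-ynoate | C/C=C/[C@@H](O)C#CC(=O)OC | intermediate
6 | methyl (4R,5E)-4-(triethylsilyloxy)hept-5-en-2-ynoate | C/C=C/[C@@H](O[Si](CC)(CC)CC)C#CC(=O)OC | intermediate
7 | methyl (2E,4R,5E)-2-[bis(2-methylpropyl)alumanyl]-4-(triethylsilyloxy)hepta-2,5-dienoate (alkenylalane) | COC(=O)/C([Al](CC(C)C)CC(C)C)=C\[C@H](O[Si](CC)(CC)CC)/C=C/C | intermediate
8 | methyl (2Z,4R,5E)-2-[(4,4,5,5-tetramethyl-1,3,2-dioxaborolan-2-yl)methyl]-4-(triethylsilyloxy)hepta-2,5-dienoate | COC(=O)/C(CB1OC(C)(C)C(C)(C)O1)=C\[C@H](O[Si](CC)(CC)CC)/C=C/C | intermediate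
9 | open-chain anti adduct, methyl ester with C8–O–B(pinacolato) (borate adduct) | C/C=C/[C@@H](O[Si](CC)(CC)CC)[C@H](C(=C)C(=O)OC)[C@@H](OB1OC(C)(C)C(C)(C)O1)CC1(C)OCCO1 | intermediate
10 | (4R,5S)-5-[(2-methyl-1,3-dioxolan-2-yl)methyl]-3-methylidene-4-[(1R,2E)-1-(triethylsilyloxy)but-2-en-1-yl]oxolan-2-one | C/C=C/[C@@H](O[Si](CC)(CC)CC)[C@@H]1C(=C)C(=O)O[C@H]1CC1(C)OCCO1 | intermediate
11 | (4S,5S)-4-[(1R,2E)-1-hydroxybut-2-en-1-yl]-3-methylidene-5-(2-oxopropyl)oxolan-2-one | C/C=C/[C@@H](O)[C@@H]1C(=C)C(=O)O[C@H]1CC(C)=O | intermediate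
12 | (1S,2E)-1-[(2S,3R)-4-methylidene-5-oxo-2-(2-oxopropyl)oxolan-3-yl]but-2-en-1-yl 2-methylprop-2-enoate | C/C=C/[C@H](OC(=O)C(C)=C)[C@@H]1C(=C)C(=O)O[C@H]1CC(C)=O | intermediate
13 | secondary ozonide of 12 (3-methyl-1,2,4-trioxolan-5-yl in place of propenyl; mixture at the two trioxolane carbons) | CC1OOC(O1)[C@H](OC(=O)C(C)=C)[C@@H]2C(=C)C(=O)O[C@H]2CC(C)=O | intermediate
14 | (1R)-1-[(2S,3R)-4-methylidene-5-oxo-2-(2-oxopropyl)oxolan-3-yl]-2-oxoethyl 2-methylprop-2-enoate | O=C[C@H](OC(=O)C(C)=C)[C@@H]1C(=C)C(=O)O[C@H]1CC(C)=O | intermediate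
15 | prop-2-yn-1-ol | C#CCO | starting material
16 | 2-iodoprop-2-en-1-ol | C=C(I)CO | intermediate
17 | 2-iodoprop-2-enal | C=C(I)C=O | intermediate
18 | ethynyl(trimethyl)silane | C#C[Si](C)(C)C | starting material
19 | (3R)-2-iodo-5-(trimethylsilyl)pent-1-en-4-yn-3-ol | C=C(I)[C@H](O)C#C[Si](C)(C)C | intermediate
20 | triethyl{[(3R)-2-iodo-5-(trimethylsilyl)pent-1-en-4-yn-3-yl]oxy}silane | C=C(I)[C@H](O[Si](CC)(CC)CC)C#C[Si](C)(C)C | intermediate
21 | (1R,2S,4S)-2-hydroxy-3-methylidene-1-[(2S,3R)-4-methylidene-5-oxo-2-(2-oxopropyl)oxolan-3-yl]-4-(triethylsilyloxy)-6-(trimethylsilyl)hex-5-yn-1-yl 2-methylprop-2-enoate | C[Si](C)(C)C#C[C@@H](O[Si](CC)(CC)CC)C(=C)[C@H](O)[C@H](OC(=O)C(C)=C)[C@@H]1C(=C)C(=O)O[C@H]1CC(C)=O | intermediate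
22 | (1R,2S,4S)-2-(tert-butyldimethylsilyloxy)-3-methylidene-1-[(2S,3R)-4-methylidene-5-oxo-2-(2-oxopropyl)oxolan-3-yl]-4-(triethylsilyloxy)-6-(trimethylsilyl)hex-5-yn-1-yl 2-methylprop-2-enoate | C[Si](C)(C)C#C[C@@H](O[Si](CC)(CC)CC)C(=C)[C@H](O[Si](C)(C)C(C)(C)C)[C@H](OC(=O)C(C)=C)[C@@H]1C(=C)C(=O)O[C@H]1CC(C)=O | intermediate
23 | (1R,2S,4S)-2-(tert-butyldimethylsilyloxy)-6-iodo-3-methylidene-1-[(2S,3R)-4-methylidene-5-oxo-2-(2-oxopropyl)oxolan-3-yl]-4-(triethylsilyloxy)hex-5-yn-1-yl 2-methylprop-2-enoate | IC#C[C@@H](O[Si](CC)(CC)CC)C(=C)[C@H](O[Si](C)(C)C(C)(C)C)[C@H](OC(=O)C(C)=C)[C@@H]1C(=C)C(=O)O[C@H]1CC(C)=O | intermediate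
24 | alkynylchromium dichloride from 23 (CrCl2 in place of iodine at C1; solvent ligands omitted) | Cl[Cr](Cl)C#C[C@@H](O[Si](CC)(CC)CC)C(=C)[C@H](O[Si](C)(C)C(C)(C)C)[C@H](OC(=O)C(C)=C)[C@@H]1C(=C)C(=O)O[C@H]1CC(C)=O | intermediate
25 | (3R,5S,6R,7R,8S,10S)-5-(tert-butyldimethylsilyloxy)-10-hydroxy-6-(methacryloyloxy)-3-(triethylsilyloxy)germacra-4(15),11(13)-dien-1-yn-12,8-olide | C=C(C)C(=O)O[C@@H]1[C@@H]2C(=C)C(=O)O[C@H]2C[C@](C)(O)C#C[C@@H](O[Si](CC)(CC)CC)C(=C)[C@@H]1O[Si](C)(C)C(C)(C)C | intermediate
26 | (3R,5S,6R,7R,8S,10S)-5-(tert-butyldimethylsilyloxy)-3,10-dihydroxy-6-(methacryloyloxy)germacra-4(15),11(13)-dien-1-yn-12,8-olide | C=C(C)C(=O)O[C@@H]1[C@@H]2C(=C)C(=O)O[C@H]2C[C@](C)(O)C#C[C@@H](O)C(=C)[C@@H]1O[Si](C)(C)C(C)(C)C | intermediate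
27 | (5S,6R,7R,8S,10S)-5-(tert-butyldimethylsilyloxy)-10-hydroxy-6-(methacryloyloxy)-3-oxogermacra-4(15),11(13)-dien-1-yn-12,8-olide | C=C(C)C(=O)O[C@@H]1[C@@H]2C(=C)C(=O)O[C@H]2C[C@](C)(O)C#CC(=O)C(=C)[C@@H]1O[Si](C)(C)C(C)(C)C | intermediate
28 | (5S,6R,7R,8S,10S)-5-(tert-butyldimethylsilyloxy)-3,10-epoxy-6-(methacryloyloxy)-1-oxogermacra-2,4(15),11(13)-trien-12,8-olide | C=C(C)C(=O)O[C@@H]1[C@@H]2C(=C)C(=O)O[C@H]2C[C@]2(C)OC(=CC2=O)C(=C)[C@@H]1O[Si](C)(C)C(C)(C)C | intermediate
29 | (5S,6R,7R,8S,10S)-3,10-epoxy-5-hydroxy-6-(methacryloyloxy)-1-oxogermacra-2,4(15),11(13)-trien-12,8-olide (CNP0142847.1) | C=C(C)C(=O)O[C@@H]1[C@@H]2C(=C)C(=O)O[C@H]2C[C@]2(C)OC(=CC2=O)C(=C)[C@@H]1O | target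

**Summary**
Total step count: 20. Longest linear sequence: 15 steps (steps 2–8, then 13–20).

Steps most likely to fail:

Step 16. The alkynylchromium intermediate may be protonated faster than it adds to the methyl ketone, and the two ketone faces may not be differentiated well enough at C10; the chelation argument is a model, not a guarantee. The fallback sets out from 22 and returns at 25. Silver-catalysed protodesilylation (AgNO3, 2,6-lutidine, acetone/H2O) would give the terminal alkyne (1R,2S,4R)-2-(tert-butyldimethylsilyloxy)-3-methylidene-1-[(2S,3R)-4-methylidene-5-oxo-2-(2-oxopropyl)oxolan-3-yl]-4-(triethylsilyloxy)hex-5-yn-1-yl 2-methylprop-2-enoate F1. Its zinc acetylide (Me2Zn, toluene) would then be added to the C10 ketone under catalyst control with Ti(OiPr)4 and BINOL (antipode chosen for the 10S face) at high dilution, so that the ligand rather than the ring conformation selects the face; aqueous work-up gives 25.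

Step 5. Carbon–carbon bond formation by the ester-deactivated allylboronate may be too slow at a temperature the enolizable ketal aldehyde tolerates, and the induction from C6 to C7 may erode. The fallback sets out from 6 and returns at 10. Hydroalumination as in step 4 but trapping with formaldehyde would give methyl (2Z,4R,5E)-2-(hydroxymethyl)-4-(triethylsilyloxy)hepta-2,5-dienoate F2, and CBr4/PPh3 would give methyl (2E,4R,5E)-2-(bromomethyl)-4-(triethylsilyloxy)hepta-2,5-dienoate F3. Chromium-catalysed 2-(alkoxycarbonyl)allylation of 2 (CrCl2 cat., Mn, TMSCl, chiral carbazole bis(oxazoline) ligand, THF, rt) would form C7–C8 under catalyst control through an equilibrating allylchromium species and give, after acidic work-up, methyl (3R,4S)-4-hydroxy-5-(2-methyl-1,3-dioxolan-2-yl)-2-methylidene-3-[(1R,2E)-1-(triethylsilyloxy)but-2-en-1-yl]pentanoate F4, which PPTS would lactonize to 10.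

Step 7. Displacement at the allylic C6 centre may go partly by the SN2' path or by elimination, and the free C6 hydroxyl of 11 may translactonize before it is activated. The fallback sets out from 10 and returns at 12. HF·pyridine would remove only the silyl ether to give (4S,5S)-4-[(1R,2E)-1-hydroxybut-2-en-1-yl]-5-[(2-methyl-1,3-dioxolan-2-yl)methyl]-3-methylideneoxolan-2-one F5, and MnO2 would oxidize it to the enone (4R,5S)-4-[(2E)-but-2-enoyl]-5-[(2-methyl-1,3-dioxolan-2-yl)methyl]-3-methylideneoxolan-2-one F6. Corey–Bakshi–Shibata reduction (oxazaborolidine antipode chosen for the 1S carbinol, catecholborane, −78 °C) would give the inverted alcohol (4S,5S)-4-[(1S,2E)-1-hydroxybut-2-en-1-yl]-5-[(2-methyl-1,3-dioxolan-2-yl)methyl]-3-methylideneoxolan-2-one F7. Methacrylic anhydride/DMAP would give (1S,2E)-1-{(2S,3R)-2-[(2-methyl-1,3-dioxolan-2-yl)methyl]-4-methylidene-5-oxooxolan-3-yl}but-2-en-1-yl 2-methylprop-2-enoate F8, and TsOH·H2O in wet acetone would release the ketone to give 12.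

**Further compounds**
F1 | step 16 | (1R,2S,4R)-2-(tert-butyldimethylsilyloxy)-3-methylidene-1-[(2S,3R)-4-methylidene-5-oxo-2-(2-oxopropyl)oxolan-3-yl]-4-(triethylsilyloxy)hex-5-yn-1-yl 2-methylprop-2-enoate | C#C[C@@H](O[Si](CC)(CC)CC)C(=C)[C@H](O[Si](C)(C)C(C)(C)C)[C@H](OC(=O)C(C)=C)[C@@H]1C(=C)C(=O)O[C@H]1CC(C)=O
F2 | step 5 | methyl (2Z,4R,5E)-2-(hydroxymethyl)-4-(triethylsilyloxy)hepta-2,5-dienoate | COC(=O)/C(CO)=C\[C@H](O[Si](CC)(CC)CC)/C=C/C
F3 | step 5 | methyl (2E,4R,5E)-2-(bromomethyl)-4-(triethylsilyloxy)hepta-2,5-dienoate | COC(=O)/C(CBr)=C\[C@H](O[Si](CC)(CC)CC)/C=C/C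
F4 | step 5 | methyl (3R,4S)-4-hydroxy-5-(2-methyl-1,3-dioxolan-2-yl)-2-methylidene-3-[(1R,2E)-1-(triethylsilyloxy)but-2-en-1-yl]pentanoate | C/C=C/[C@@H](O[Si](CC)(CC)CC)[C@H](C(=C)C(=O)OC)[C@@H](O)CC1(C)OCCO1
F5 | step 7 | (4S,5S)-4-[(1R,2E)-1-hydroxybut-2-en-1-yl]-5-[(2-methyl-1,3-dioxolan-2-yl)methyl]-3-methylideneoxolan-2-one | C/C=C/[C@@H](O)[C@@H]1C(=C)C(=O)O[C@H]1CC1(C)OCCO1
F6 | step 7 | (4R,5S)-4-[(2E)-but-2-enoyl]-5-[(2-methyl-1,3-dioxolan-2-yl)methyl]-3-methylideneoxolan-2-one | C/C=C/C(=O)[C@@H]1C(=C)C(=O)O[C@H]1CC1(C)OCCO1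
F7 | step 7 | (4S,5S)-4-[(1S,2E)-1-hydroxybut-2-en-1-yl]-5-[(2-methyl-1,3-dioxolan-2-yl)methyl]-3-methylideneoxolan-2-one | C/C=C/[C@H](O)[C@@H]1C(=C)C(=O)O[C@H]1CC1(C)OCCO1
F8 | step 7 | (1S,2E)-1-{(2S,3R)-2-[(2-methyl-1,3-dioxolan-2-yl)methyl]-4-methylidene-5-oxooxolan-3-yl}but-2-en-1-yl 2-methylprop-2-enoate | C/C=C/[C@H](OC(=O)C(C)=C)[C@@H]1C(=C)C(=O)O[C@H]1CC1(C)OCCO1
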